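Read the late rows first.

| setting | south-west | north-east | flask |
|---|---|---|---|
| starting material | 0.090 M | 0.090 M | 0.090 M |
| second substrate | 0.045 M | 0.030 M | 0.0450 M |
| reagent | 0.117 M | 0.117 M | 0.117 M |
| free catalyst | 1.7 mM | 1.7 mM | 1.7 mM |
| temperature | 25 °C | 31 °C | 25 °C |
| remark | the very flask that is asked about, followed so far | run made earlier |  |
| time |  |  | 6.0 min |

- south-west (time / min: target / %, starting material / %): 0.250: 10.4, 86.8; 0.667: 21.8, 72.3; 1.33: 35.7, 56.2; 2.00: 44.3, 45.6; 3.00: 52.9, 37.1; 4.00: 56.3, 32.3; 5.00: 58.5, 28.5
- north-east (time / s: target / %, starting material / %): 10.0: 8.2, 87.8; 15.0: 11.0, 84.9; 25.0: 17.5, 75.3; 40.0: 25.6, 66.4; 50.0: 28.9, 62.2; 80.0: 40.1, 49.3; 120: 46.7, 39.3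

(readings scatter by 0.5 percentage points)

- ash: change nothing and wait 12 min more
- cedar: at 6.0 min take out 90 % of the target then present, then wait 12 min
- birch: at 6.0 min raise the temperature by 20 K, then wait 12 min
- elm: at 6.0 min add free catalyst, 50.0 % of the amount charged, then wait 12 min
- maple: at 6.0 min add reagent, 100 % of the amount charged, then wait 12 min

- target taken out counts as made
- additions bring no volume worth counting

- target, in percent of the starting material first charged, at 6.0 min
- what to do for the largest gain in target; "none" if nothing gains more than 2 percentage points (ash / cedar / birch / elm / maple / none)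
- target present, with what was taken out counted in, in percent of the starting material first charged, after cedar
- target present, with what was taken out counted in, in percent of the starting material first charged, after maple

The south-west run is this flask followed up to 5.00 min, so the answer to "now" lies one short step past its last row, and what you need is a correction to 58.5 % of target, not a new curve. Over the whole run, target per point of starting material lost is 0.818, but that average carries the early rows. Between 3.00 min and 5.00 min target gains 5.6 percentage points while starting material loses 8.6 points, so the marginal yield, the target gained per point of starting material lost over the latest stretch (a differential selectivity), is 0.651, lower than the average, and as a reading it carries the scatter of its rows.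

If starting material falls once more by its last step, to 24.7 %, my own reckoning for 6.0 min is 61.0 % of target. If maple then uses up what remains, the same reckoning puts it at 77.1 %, as an estimate.

The forecast differs: 60.4 % now, maple as the best choice, 69 % after cedar and 81 % after maple, the last resting on its remark that “Selectivity stays about 0.8 throughout”.

The simulation gives 58.9 %, maple, 64.8 % after cedar and 73.1 % after maple.

    reagent + catalyst intermediate A ⇌ free catalyst + target (K = 2.10, k = 6.10 /M/s, Ea = 37.0 kJ/mol, ΔH = 32.0 kJ/mol)
    second substrate + free catalyst ⇌ catalyst intermediate B (K = 210 /M, k = 23.0 /M/s, Ea = 39.0 kJ/mol, ΔH = 34.0 kJ/mol)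
    starting material + free catalyst ⇌ catalyst intermediate A (K = 54.0 /M, k = 110 /M/s, Ea = 42.0 kJ/mol, ΔH = −71.0 kJ/mol)
    reagent + catalyst intermediate B → free catalyst + second product (k = 2.70 /M/s, Ea = 44.0 kJ/mol)
    starting material + reagent → uncatalysed product (k = 0.0140 /M/s, Ea = 70.0 kJ/mol)
    (constants at 25 °C)

Put 0.651 on the 27.7 % of starting material standing in this flask at 6.0 min and maple comes to 76.9 %, still above the 73.1 % it gives. In this flask at 6.0 min, the step between reagent + catalyst intermediate A and free catalyst + target, taken by itself and both ways together, relaxes with a half-life of 2.48 s, short against 6.0 min. With 17 % of the reagent left at that moment, ash ends 8.4 points below the target of 6.0 min.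

In the neighbour with [second substrate] = 0.18 M, 50.7 % of the starting material is left at 6.0 min, so 0.651 on the part used gives 32.1 % of target; the computed value in that neighbour is 32.3 %.

The runs were computed with constants of no real substance, and the scatter is random.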